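One molecule of starting material is easy to follow: suppose it needs one partner to become target. Target then has a ceiling C, the partner charged over the starting material charged, with partner as the limiting reagent while that ratio stays below the whole charge.

| setting | birch | ash | oak | spring | dusk |
|---|---|---|---|---|---|
| starting material | 0.37 M | 0.37 M | 0.55 M | 0.37 M | 0.37 M |
| partner | 0.15 M | 0.59 M | 0.296 M | 0.296 M | 0.296 M |
| temperature | 105 °C | 118 °C | 105 °C | 110 °C | 125 °C |
| remark | run made earlier | run made earlier | run made earlier |  |  |
| time |  |  |  | 3.0 d | 3.0 d |

| run | time / d | target / % | starting material / % |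
|---|---|---|---|
| birch | 0.500 | 35.6 | 40.7 |
| birch | 1.04 | 40.9 | 20.5 |
| birch | 1.25 | 40.5 | 13.8 |
| birch | 2.08 | 41.9 | 10.5 |
| birch | 2.50 | 40.1 | 11.7 |
| ash | 0.208 | 72.7 | 25.8 |
| ash | 0.333 | 88.4 | 11.9 |
| ash | 0.625 | 98.3 | 2.1 |
| ash | 1.25 | 98.1 | 0 |
| ash | 2.50 | 101.2 | 0 |
| oak | 0.500 | 46.2 | 39.0 |
| oak | 1.04 | 52.4 | 18.3 |
| oak | 1.25 | 52.6 | 15.1 |
| oak | 2.08 | 53.6 | 9.4 |
| oak | 2.50 | 54.5 | 8.1 |

(standard deviation of a reading: 1 percentage point)

- the numbers in the tables scatter with a standard deviation of 1 percentage point
- a reading or a percentage of target counts all its forms, free or not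

1. the best flask by amount of target, in percent of the starting material charged; "all alike" if 1.5 percentage points covers them all (spring / dusk / all alike)
2. amount of target at the end, in percent of the starting material charged, spring
3. amount of target at the end, in percent of the starting material charged, dusk

Birch tests this: C is 40.5%, and target last reads 40.1%. Oak agrees, with C at 53.8% and a last reading of 54.5%. But the ratio in ash is 159%, above the whole charge, so starting material is the limit there and target reads 101.2%. Ash also shows no fall of target, from 98.1% at 1.25 d to 101.2% at 2.50 d.

Time is the next fork. In birch, starting material falls to half between 0.500 d and 1.04 d, a reading of 0.540 d for that one halving at 105 °C. So the 3.0 d allowed is longer than that, and spring is hotter than birch.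

Spring and dusk carry the same charge, so the reckoning here gives both 80.0%, the ceiling, partner charged over starting material charged. But dusk, at 125 °C, is hotter than any run, so its figure is the less safe.

The forecast gives 80% for spring and 80% for dusk, hence all alike, on the ground that “target plateaus at the partner/starting-material ratio”.

The simulation gives 80.0% in spring and 80.0% in dusk, so the two flasks count as all alike. The steps behind these numbers are:

    starting material ⇌ open intermediate (K = 3.60, k = 0.130 h⁻¹, Ea = 112 kJ mol⁻¹, ΔH = −49.0 kJ mol⁻¹)
    partner → second intermediate (k = 0.290 h⁻¹, Ea = 112 kJ mol⁻¹)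
    open intermediate + second intermediate → target (k = 36.0 L mol⁻¹ h⁻¹, Ea = 89.0 kJ mol⁻¹)
    crystals ⇌ target, rate k4*(cs4 - [target]) while solid is left; crystals form when [target] > cs4 (solubility = 0.260 M, k = 0.930 h⁻¹)
    (constants at 110 °C)

At 3.00 d, spring holds 0% of its partner's own charge, and the starting material not turned to target stands as 4.35% starting material and 15.7% open intermediate. With partner held, the ceiling 80.0% shrinks as starting material grows: the neighbour flask, spring with 0.93 M of starting material, has a ceiling of 31.8%, and its target ends at 31.8%.

All runs are calculated from invented constants; scatter was added.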